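The neighbour recipe, the alpha charge read at 40 min, leaves me deciding how long the next run should stand, so I set one charge beside three stopping times.

    2 starting material → homo dimer (k1 = 0.020 M⁻¹ min⁻¹)
    starting material + target → side product (k2 = 7.1 M⁻¹ min⁻¹)
    starting material + reagent ⇌ target (K3 = 18 M⁻¹, k3 = 8.8 M⁻¹ min⁻¹)
    starting material + second substrate → cross product (k4 = 0.12 M⁻¹ min⁻¹)
    second substrate + reagent → second product (k5 = 0.39 M⁻¹ min⁻¹)

all flasks: starting material 0.010 M; reagent 0.0120 M; second substrate 0.0200 M
- theta: time 20 min
- alpha: time 25 min
- zeta: time 30 min

* which of these there is most of at the end, counted by the starting material in it, theta (cross product / starting material / side product / target)
* which of these there is most of at the end, counted by the starting material in it, alpha (cross product / starting material / side product / target)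
* which of these there is most of at the end, counted by the starting material in it, zeta (cross product / starting material / side product / target)
* amount of the one of these that there is most of at the end, in percent of the starting material charged, theta
* amount of the one of these that there is most of at the end, in percent of the starting material charged, alpha
* amount of the one of these that there is most of at the end, in percent of the starting material charged, zeta

- percent here means starting material units held: one side product or homo dimer counts as two
- for a step with 2 of a species take k times the square, and two of it per event
- run time (theta): 20 min

I turn the constants into times at the charged amounts. In theta, the reversible step relaxes in 1.47 min, far shorter than the run, so I treat it as a pre-equilibrium. Target has a half-life of 9.8 min by the side-product step, while starting material has 4.8 h by the cross step, long against the run, and its first half-life by dimerisation is 41.7 h. I therefore take the side-product step as the drain in my reckoning, because target's half-life by it is shorter than starting material's by the cross step. Each event takes one free starting material and one target, two units of the pool, where the pool is free starting material plus target.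

Let g be target over free starting material at pre-equilibrium, K times free reagent. The charged reagent gives 0.22, which ties up about 0.00178 M of reagent, and what remains gives:

g = 0.184

With g held fixed and this step as the drain, the pool then falls at second order. I call τ the drain time, the time at which side product has taken half of the charged pool:

τ = (1 + g)^2 / (2 k g c) = 53.6 min, with k = 7.1 M⁻¹ min⁻¹ and c = 0.010 M

pool = charge / (1 + t/τ), and free starting material = pool / (1 + g)

Theta: starting material, 61.5%

Alpha: starting material, 57.6%

Zeta: starting material, 54.2%

I hold g fixed although each event carries off one reagent and the second-product step uses reagent too, so the split is the softer part of this reckoning. By this reckoning, going from 20 min to 30 min costs the pool 8.71% of the charge, so I plan the stop at 20 min.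

The forecast gives starting material at 64.7% for theta, starting material at 61% for alpha and starting material at 57.7% for zeta, on the ground “so most of the charge stays as free starting material”. My theta figure stands lower.

The flasks give starting material at 63.8% in theta, starting material at 60.1% in alpha and starting material at 56.9% in zeta. With the side-product step struck out, theta ends at 81.9% of starting material. Free starting material and target together hold 73.1% in theta, where τ of 53.6 min gives a pool of 72.8%. For the alpha charge read at 40 min, τ gives 57.3%, and that flask holds 51.6% free plus 6.34% as target, 57.9% together.

(The numbers are assumed, and the outcome is calculated.)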